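**Plan**

- Retrosynthesis (oxane numbered O1, C2 with the arylethyl chain, C4 with the acetoxy group, C6 with the trioxygenated aryl ring): the acetate and the O-protecting groups are removed first, then the ring is cut at C5–C6, then at the O1–C6 ether bond, and last at C2–C3 (propargyl addition to a 3-arylpropanal).
- Forward: each commercial arene is elaborated on its own, the halves are joined through O1 by benzylic etherification, the terminal alkyne becomes an enol acetate, and the oxane, the only ring of the target that has to be built, is closed by C5–C6 bond formation.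
- Enabling feature: C6 is both α to the ring oxygen O1 and benzylic to the 3,4,5-trioxygenated ring. In an open-chain benzyl ether that already holds O1–C6, this carbon can give up hydride to an oxidant and become an oxocarbenium carbon within reach of a carbon nucleophile on the C2 side chain.
- Stereochemistry: C2 (S) comes from a catalyst-controlled propargylation, C6 (S) is relayed from C2 through a chair transition state (2,6-cis), and C4 (S, axial oxygen) comes from equatorial hydride delivery to the ring ketone.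
- Protection: the guaiacyl phenol is carried as a benzyl ether and the catechol as a diphenylmethylene ketal (no C–H at the ketal carbon, para oxygen held coplanar with the ring); one hydrogenolysis removes both at the end.

Key step: step 9

Remark: (R)-TRIP is assumed to attack the same aldehyde face here as it does with aryl aldehydes, which for this unbranched aldehyde corresponds to the (S)-alcohol; if the sense proves opposite, the (S)-catalyst is used in the same way.

**Route**

Step 1
Reactants: 1 dihydroferulic acid, 3-(4-hydroxy-3-methoxyphenyl)propanoic acid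
Product: 2 benzyl 3-[4-(benzyloxy)-3-methoxyphenyl]propanoate
Conditions: BnBr (2.4 equiv), K2CO3, DMF, 60 °C
Reagents that add atoms: benzyl bromide, BrCc1ccccc1
Why: Double Williamson-type O-alkylation (SN2) of the phenoxide and the carboxylate with a reactive benzylic halide should cap both acidic sites in one operation and leave an ester that serves as the handle for partial reduction.

Step 2
Reactants: 2 benzyl 3-[4-(benzyloxy)-3-methoxyphenyl]propanoate
Product: 4 3-[4-(benzyloxy)-3-methoxyphenyl]propanal, via aluminium hemiacetal 3 (not isolated)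
Conditions: i-Bu2AlH (1.1 equiv), CH2Cl2, −78 °C; then MeOH, aq. potassium sodium tartrate
Reagents that add atoms: none
Why: Partial ester reduction with i-Bu2AlH should stop at the aldehyde stage because the tetrahedral aluminium hemiacetal 3 is stable at −78 °C and collapses only on aqueous work-up, while the aryl benzyl ether is inert to the hydride.

Step 3
Reactants: 4 3-[4-(benzyloxy)-3-methoxyphenyl]propanal; 5 allenylboronic acid pinacol ester
Product: 7 (3S)-1-[4-(benzyloxy)-3-methoxyphenyl]hex-5-yn-3-ol, via pinacol borate ester 6 (not isolated)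
Conditions: (R)-TRIP phosphoric acid [(R)-3,3′-bis(2,4,6-triisopropylphenyl)-1,1′-binaphthyl-2,2′-diyl hydrogen phosphate, 10 mol%], 4 Å MS, toluene, 0 °C to rt; aq. NaHCO3 work-up
Reagents that add atoms: none
Why: Chiral phosphoric acid-catalysed asymmetric propargylboration, in which the acid hydrogen-bonds to a boronate oxygen while its P=O oxygen holds the formyl hydrogen, so that γ-selective (SE2′) transfer through a six-membered chair transition state inside the chiral pocket fixes the aldehyde face and sets the carbinol carbon as S before borate 6 is hydrolysed on work-up.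

Step 4
Reactants: 8 5-hydroxyvanillin, 3,4-dihydroxy-5-methoxybenzaldehyde
Product: 9 7-methoxy-2,2-diphenyl-1,3-benzodioxole-5-carbaldehyde
Conditions: Ph2CCl2 (1.3 equiv), Ph2O, 175 °C
Reagents that add atoms: dichlorodiphenylmethane, ClC(Cl)(c1ccccc1)c1ccccc1
Why: Ketalisation of the catechol by twofold nucleophilic substitution at the benzhydrylic gem-dichloride should be driven by loss of HCl gas and can only engage the two adjacent hydroxyls in a five-membered ring, leaving the aldehyde and the methyl ether untouched.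

Step 5
Reactants: 9 7-methoxy-2,2-diphenyl-1,3-benzodioxole-5-carbaldehyde
Product: 10 (7-methoxy-2,2-diphenyl-1,3-benzodioxol-5-yl)methanol
Conditions: NaBH4, MeOH–THF, 0 °C
Reagents that add atoms: none
Why: Borohydride reduction of an aryl aldehyde is chemoselective and the ketal is stable to the mildly basic medium.

Step 6
Reactants: 10 (7-methoxy-2,2-diphenyl-1,3-benzodioxol-5-yl)methanol
Product: 11 (7-methoxy-2,2-diphenyl-1,3-benzodioxol-5-yl)methyl 2,2,2-trichloroacetimidate
Conditions: Cl3CCN (2 equiv), DBU (10 mol%), CH2Cl2, 0 °C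
Reagents that add atoms: trichloroacetonitrile, ClC(Cl)(Cl)C#N
Why: Base-catalysed addition of the benzylic alkoxide to the electron-poor nitrile (imidate formation) turns the hydroxyl into a leaving group that can be activated later under nearly neutral conditions.

Step 7
Reactants: 7 (3S)-1-[4-(benzyloxy)-3-methoxyphenyl]hex-5-yn-3-ol; 11 (7-methoxy-2,2-diphenyl-1,3-benzodioxol-5-yl)methyl 2,2,2-trichloroacetimidate
Product: 12 5-[({(3S)-1-[4-(benzyloxy)-3-methoxyphenyl]hex-5-yn-3-yl}oxy)methyl]-7-methoxy-2,2-diphenyl-1,3-benzodioxole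
Conditions: La(OTf)3 (5 mol%), toluene, 0 °C to rt
Reagents that add atoms: none
Why: Acid-catalysed trichloroacetimidate O-benzylation, in which Lewis-acid activation of the imidate releases a benzylic cation stabilised by the para ring oxygen that the secondary hydroxyl traps with loss of trichloroacetamide; the carbinol C–O bond is never broken, so the S configuration is kept, and the mild catalyst should spare the ketal and the alkyne.

Step 8
Reactants: 12 5-[({(3S)-1-[4-(benzyloxy)-3-methoxyphenyl]hex-5-yn-3-yl}oxy)methyl]-7-methoxy-2,2-diphenyl-1,3-benzodioxole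
Product: 13 (4S)-6-[4-(benzyloxy)-3-methoxyphenyl]-4-[(7-methoxy-2,2-diphenyl-1,3-benzodioxol-5-yl)methoxy]hex-1-en-2-yl acetate
Conditions: [RuCl2(p-cymene)]2 (2 mol%), P(2-furyl)3 (4 mol%), Na2CO3 (cat.), AcOH (2 equiv), toluene, 80 °C
Reagents that add atoms: acetic acid, CC(=O)O
Why: Ruthenium-catalysed Markovnikov hydro-acyloxylation of the terminal alkyne, with acetate adding to the internal carbon of the metal-bound alkyne, should give the 2-acetoxy-1-alkene under anhydrous, weakly acidic conditions that the ethers and the ketal tolerate.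

Step 9
Reactants: 13 (4S)-6-[4-(benzyloxy)-3-methoxyphenyl]-4-[(7-methoxy-2,2-diphenyl-1,3-benzodioxol-5-yl)methoxy]hex-1-en-2-yl acetate
Product: 16 (2S,6S)-2-{2-[4-(benzyloxy)-3-methoxyphenyl]ethyl}-6-(7-methoxy-2,2-diphenyl-1,3-benzodioxol-5-yl)oxan-4-one, via oxocarbenium ion 14 (not isolated), via acetoxycarbenium ion 15 (not isolated)
Conditions: DDQ (2 equiv), 2,6-dichloropyridine (4 equiv), LiClO4 (0.2 equiv), 4 Å MS, ClCH2CH2Cl, rt
Reagents that add atoms: none
Why: DDQ should oxidise the trioxygenated arene by electron transfer and then take the hydrogen atom of the ether CH2 (net hydride abstraction), giving the (E)-oxocarbenium ion 14 paired with the hydroquinone monoanion. The terminal carbon of the 2-acetoxyalkene then adds to C6 to give acetoxycarbenium ion 15, which passes its acetyl group to the hydroquinone anion and leaves the C4 ketone; the closest known reaction type is the DDQ-mediated oxidative C–H cleavage of arylmethyl ethers with intramolecular enol acetate capture, a Prins/Mukaiyama-type cyclisation. The oxane is closed by C5–C6 bond formation in a 6-endo-trig mode, with both the C=O+ bond and the enol C=C bond inside the forming ring. C6 is set by the existing C2 stereocentre: in the chair transition state the arylethyl chain sits equatorial and the (E) geometry of the oxocarbenium ion places the aryl group pseudo-equatorial, which should give the 2,6-cis (6S) ring. The step needs oxidation at the ether CH2 in preference to the ArCH2 and OCH2Ph positions of the guaiacyl half, and this is secured because only that C–H is both α to oxygen and conjugated to an arene whose para oxygen is locked coplanar in the benzodioxole, while the ketal carbon has no hydrogen and 2,6-dichloropyridine buffers the acidic hydroquinone.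

Step 10
Reactants: 16 (2S,6S)-2-{2-[4-(benzyloxy)-3-methoxyphenyl]ethyl}-6-(7-methoxy-2,2-diphenyl-1,3-benzodioxol-5-yl)oxan-4-one
Product: 17 (2S,4S,6S)-2-{2-[4-(benzyloxy)-3-methoxyphenyl]ethyl}-6-(7-methoxy-2,2-diphenyl-1,3-benzodioxol-5-yl)oxan-4-ol
Conditions: LiBH(s-Bu)3 (1.3 equiv), THF, −78 °C; then NaOH, H2O2, 0 °C
Reagents that add atoms: none
Why: Substrate-controlled ketone reduction with a bulky trialkylborohydride: the ring is locked by its two equatorial substituents and the axial trajectory is blocked by the axial hydrogens at C2 and C6, so hydride should enter equatorially and place the new C4 hydroxyl axial, trans to both substituents (4S).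

Step 11
Reactants: 17 (2S,4S,6S)-2-{2-[4-(benzyloxy)-3-methoxyphenyl]ethyl}-6-(7-methoxy-2,2-diphenyl-1,3-benzodioxol-5-yl)oxan-4-ol
Product: 18 (2S,4S,6S)-2-{2-[4-(benzyloxy)-3-methoxyphenyl]ethyl}-6-(7-methoxy-2,2-diphenyl-1,3-benzodioxol-5-yl)oxan-4-yl acetate
Conditions: Ac2O, pyridine, DMAP (cat.), CH2Cl2, rt
Reagents that add atoms: acetic anhydride, CC(=O)OC(C)=O
Why: DMAP-catalysed O-acylation of the only free hydroxyl proceeds at oxygen with retention at C4, and doing it before the phenols are unmasked makes the acetylation site-specific.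

Step 12
Reactants: 18 (2S,4S,6S)-2-{2-[4-(benzyloxy)-3-methoxyphenyl]ethyl}-6-(7-methoxy-2,2-diphenyl-1,3-benzodioxol-5-yl)oxan-4-yl acetate
Product: 19 (2S,4S,6S)-2-(3,4-dihydroxy-5-methoxyphenyl)-6-[2-(4-hydroxy-3-methoxyphenyl)ethyl]oxan-4-yl acetate (CNP0143286.2)
Conditions: H2 (1 atm), Pd/C (10 wt%), EtOAc–MeOH, rt
Reagents that add atoms: none
Why: Heterogeneous catalytic hydrogenolysis should cleave the aryl benzyl ether and the doubly benzylic C–O bonds of the diphenylmethylene ketal (as toluene and diphenylmethane) faster than the ring O1–C6 bond in a neutral solvent, and it touches neither the acetate nor any stereocentre.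

**Compound list**

1 | dihydroferulic acid, 3-(4-hydroxy-3-methoxyphenyl)propanoic acid | COc1cc(CCC(=O)O)ccc1O | starting material
2 | benzyl 3-[4-(benzyloxy)-3-methoxyphenyl]propanoate | COc1cc(CCC(=O)OCc2ccccc2)ccc1OCc1ccccc1 | intermediate
3 | diisobutylaluminium hemiacetal of 2, {1-(benzyloxy)-3-[4-(benzyloxy)-3-methoxyphenyl]propoxy}diisobutylalumane | COc1cc(CCC(OCc2ccccc2)O[Al](CC(C)C)CC(C)C)ccc1OCc1ccccc1 | intermediate
4 | 3-[4-(benzyloxy)-3-methoxyphenyl]propanal | COc1cc(CCC=O)ccc1OCc1ccccc1 | intermediate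
5 | allenylboronic acid pinacol ester, 4,4,5,5-tetramethyl-2-(propa-1,2-dienyl)-1,3,2-dioxaborolane | C=C=CB1OC(C)(C)C(C)(C)O1 | starting material
6 | pinacol borate ester of 7, 2-({(3S)-1-[4-(benzyloxy)-3-methoxyphenyl]hex-5-yn-3-yl}oxy)-4,4,5,5-tetramethyl-1,3,2-dioxaborolane | COc1cc(CC[C@H](OB2OC(C)(C)C(C)(C)O2)CC#C)ccc1OCc1ccccc1 | intermediate
7 | (3S)-1-[4-(benzyloxy)-3-methoxyphenyl]hex-5-yn-3-ol | COc1cc(CC[C@H](O)CC#C)ccc1OCc1ccccc1 | intermediate
8 | 5-hydroxyvanillin, 3,4-dihydroxy-5-methoxybenzaldehyde | COc1cc(C=O)cc(O)c1O | starting material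
9 | 7-methoxy-2,2-diphenyl-1,3-benzodioxole-5-carbaldehyde | COc1cc(C=O)cc2OC(c3ccccc3)(c3ccccc3)Oc12 | intermediate
10 | (7-methoxy-2,2-diphenyl-1,3-benzodioxol-5-yl)methanol | COc1cc(CO)cc2OC(c3ccccc3)(c3ccccc3)Oc12 | intermediate
11 | (7-methoxy-2,2-diphenyl-1,3-benzodioxol-5-yl)methyl 2,2,2-trichloroacetimidate | COc1cc(COC(=N)C(Cl)(Cl)Cl)cc2OC(c3ccccc3)(c3ccccc3)Oc12 | intermediate
12 | 5-[({(3S)-1-[4-(benzyloxy)-3-methoxyphenyl]hex-5-yn-3-yl}oxy)methyl]-7-methoxy-2,2-diphenyl-1,3-benzodioxole | COc1cc(CC[C@H](OCc2cc(OC)c3OC(c4ccccc4)(c4ccccc4)Oc3c2)CC#C)ccc1OCc1ccccc1 | intermediate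
13 | (4S)-6-[4-(benzyloxy)-3-methoxyphenyl]-4-[(7-methoxy-2,2-diphenyl-1,3-benzodioxol-5-yl)methoxy]hex-1-en-2-yl acetate | COc1cc(CC[C@H](OCc2cc(OC)c3OC(c4ccccc4)(c4ccccc4)Oc3c2)CC(=C)OC(C)=O)ccc1OCc1ccccc1 | intermediate
14 | (E)-oxocarbenium ion, {(3S)-5-acetoxy-1-[4-(benzyloxy)-3-methoxyphenyl]hex-5-en-3-yl}[(7-methoxy-2,2-diphenyl-1,3-benzodioxol-5-yl)methylidene]oxonium | COc1cc(CC[C@H](/[O+]=C/c2cc(OC)c3OC(c4ccccc4)(c4ccccc4)Oc3c2)CC(=C)OC(C)=O)ccc1OCc1ccccc1 | intermediate
15 | ring-closed acetoxycarbenium ion, acetyl[(2S,6S)-2-{2-[4-(benzyloxy)-3-methoxyphenyl]ethyl}-6-(7-methoxy-2,2-diphenyl-1,3-benzodioxol-5-yl)oxan-4-ylidene]oxonium | COc1cc(CC[C@H]2CC(=[O+]C(C)=O)C[C@@H](c3cc(OC)c4OC(c5ccccc5)(c5ccccc5)Oc4c3)O2)ccc1OCc1ccccc1 | intermediate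
16 | (2S,6S)-2-{2-[4-(benzyloxy)-3-methoxyphenyl]ethyl}-6-(7-methoxy-2,2-diphenyl-1,3-benzodioxol-5-yl)oxan-4-one | COc1cc(CC[C@H]2CC(=O)C[C@@H](c3cc(OC)c4OC(c5ccccc5)(c5ccccc5)Oc4c3)O2)ccc1OCc1ccccc1 | intermediate
17 | (2S,4S,6S)-2-{2-[4-(benzyloxy)-3-methoxyphenyl]ethyl}-6-(7-methoxy-2,2-diphenyl-1,3-benzodioxol-5-yl)oxan-4-ol | COc1cc(CC[C@H]2C[C@H](O)C[C@@H](c3cc(OC)c4OC(c5ccccc5)(c5ccccc5)Oc4c3)O2)ccc1OCc1ccccc1 | intermediate
18 | (2S,4S,6S)-2-{2-[4-(benzyloxy)-3-methoxyphenyl]ethyl}-6-(7-methoxy-2,2-diphenyl-1,3-benzodioxol-5-yl)oxan-4-yl acetate | COc1cc(CC[C@H]2C[C@H](OC(C)=O)C[C@@H](c3cc(OC)c4OC(c5ccccc5)(c5ccccc5)Oc4c3)O2)ccc1OCc1ccccc1 | intermediate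
19 | (2S,4S,6S)-2-(3,4-dihydroxy-5-methoxyphenyl)-6-[2-(4-hydroxy-3-methoxyphenyl)ethyl]oxan-4-yl acetate, CNP0143286.2 | COc1cc(CC[C@H]2C[C@H](OC(C)=O)C[C@@H](c3cc(O)c(O)c(OC)c3)O2)ccc1O | target

**Step count and risks**

Total step count: 12. Longest linear sequence: 9 steps (1 to 19 through steps 1, 2, 3, 7–12; the branch from 8 through steps 4–6 and 7–12 is equally long).

Steps most likely to fail:

1. Step 9. Hydrogen abstraction may occur at the benzylic CH2 of the guaiacyl half or at the C6–H of the product, or ionisation may be too slow for clean closure. Fallback, setting out from alcohol 7 and aldehyde 9 and returning at ketone 16, closes the ring at O1–C6 by oxa-Michael addition instead. Alcohol 7 would be silylated (TBSCl, imidazole, DMF) to tert-butyl({(3S)-1-[4-(benzyloxy)-3-methoxyphenyl]hex-5-yn-3-yl}oxy)dimethylsilane F1. Its lithium acetylide (n-BuLi, THF, −78 °C) would add to aldehyde 9 to give (5S)-7-[4-(benzyloxy)-3-methoxyphenyl]-5-[(tert-butyldimethylsilyl)oxy]-1-(7-methoxy-2,2-diphenyl-1,3-benzodioxol-5-yl)hept-2-yn-1-ol F2, as carbinol epimers of no consequence. Meyer–Schuster rearrangement (Ph3PAuNTf2 cat., MeOH, toluene, rt) would convert it into (1E,5S)-7-[4-(benzyloxy)-3-methoxyphenyl]-5-[(tert-butyldimethylsilyl)oxy]-1-(7-methoxy-2,2-diphenyl-1,3-benzodioxol-5-yl)hept-1-en-3-one F3. Desilylation with TBAF in THF would give (1E,5S)-7-[4-(benzyloxy)-3-methoxyphenyl]-5-hydroxy-1-(7-methoxy-2,2-diphenyl-1,3-benzodioxol-5-yl)hept-1-en-3-one F4, which with catalytic KOt-Bu should close by reversible 6-endo-trig oxa-Michael addition to the thermodynamically preferred 2,6-cis ketone 16.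

2. Step 3. Facial discrimination may be insufficient for an unbranched aliphatic aldehyde, and the enantiomeric purity cannot be raised later because every other stereocentre is relayed from C2. Fallback, setting out from aldehyde 4 and returning at alcohol 7, takes the stereocentre from a kinetic resolution. Corey–Chaykovsky methylenation (Me3S+ I−, NaH, DMSO–THF) would give racemic 2-{2-[4-(benzyloxy)-3-methoxyphenyl]ethyl}oxirane F5. Hydrolytic kinetic resolution with (S,S)-(salen)Co(OAc) and 0.55 equiv of water, the catalyst enantiomer expected to leave the (S)-epoxide, would give (2S)-2-{2-[4-(benzyloxy)-3-methoxyphenyl]ethyl}oxirane F6, separable from (2R)-4-[4-(benzyloxy)-3-methoxyphenyl]butane-1,2-diol F7. Opening of F6 at its terminal carbon with LiC≡CH·H2NCH2CH2NH2 in DMSO would give 7 with the carbinol centre untouched.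

3. Step 12. Over-reduction may open the benzylic O1–C6 bond of the oxane while the slower ketal cleavage is pushed to completion. Fallback, setting out from acetate 18 and returning at target 19, separates the two deprotections and removes the ketal without hydrogen. Hydrolysis in AcOH–H2O (4:1) at 80 °C would release benzophenone and give (2S,4S,6S)-2-{2-[4-(benzyloxy)-3-methoxyphenyl]ethyl}-6-(3,4-dihydroxy-5-methoxyphenyl)oxan-4-yl acetate F8. The remaining aryl benzyl ether, which is cleaved far faster than a benzylic alkyl ether, would then be removed by brief exposure to H2 and Pd/C in EtOAc to give 19.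

**Further compounds**

F1 | step 9 | tert-butyl({(3S)-1-[4-(benzyloxy)-3-methoxyphenyl]hex-5-yn-3-yl}oxy)dimethylsilane | COc1cc(CC[C@H](O[Si](C)(C)C(C)(C)C)CC#C)ccc1OCc1ccccc1
F2 | step 9 | (5S)-7-[4-(benzyloxy)-3-methoxyphenyl]-5-[(tert-butyldimethylsilyl)oxy]-1-(7-methoxy-2,2-diphenyl-1,3-benzodioxol-5-yl)hept-2-yn-1-ol | COc1cc(CC[C@H](O[Si](C)(C)C(C)(C)C)CC#CC(O)c2cc(OC)c3OC(c4ccccc4)(c4ccccc4)Oc3c2)ccc1OCc1ccccc1
F3 | step 9 | (1E,5S)-7-[4-(benzyloxy)-3-methoxyphenyl]-5-[(tert-butyldimethylsilyl)oxy]-1-(7-methoxy-2,2-diphenyl-1,3-benzodioxol-5-yl)hept-1-en-3-one | COc1cc(CC[C@H](O[Si](C)(C)C(C)(C)C)CC(=O)/C=C/c2cc(OC)c3OC(c4ccccc4)(c4ccccc4)Oc3c2)ccc1OCc1ccccc1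
F4 | step 9 | (1E,5S)-7-[4-(benzyloxy)-3-methoxyphenyl]-5-hydroxy-1-(7-methoxy-2,2-diphenyl-1,3-benzodioxol-5-yl)hept-1-en-3-one | COc1cc(CC[C@H](O)CC(=O)/C=C/c2cc(OC)c3OC(c4ccccc4)(c4ccccc4)Oc3c2)ccc1OCc1ccccc1
F5 | step 3 | racemic 2-{2-[4-(benzyloxy)-3-methoxyphenyl]ethyl}oxirane | COc1cc(CCC2CO2)ccc1OCc1ccccc1
F6 | step 3 | (2S)-2-{2-[4-(benzyloxy)-3-methoxyphenyl]ethyl}oxirane | COc1cc(CC[C@H]2CO2)ccc1OCc1ccccc1
F7 | step 3 | (2R)-4-[4-(benzyloxy)-3-methoxyphenyl]butane-1,2-diol | COc1cc(CC[C@@H](O)CO)ccc1OCc1ccccc1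
F8 | step 12 | (2S,4S,6S)-2-{2-[4-(benzyloxy)-3-methoxyphenyl]ethyl}-6-(3,4-dihydroxy-5-methoxyphenyl)oxan-4-yl acetate | COc1cc(CC[C@H]2C[C@H](OC(C)=O)C[C@@H](c3cc(O)c(O)c(OC)c3)O2)ccc1OCc1ccccc1
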